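**Retrosyn­thetic overview**

- Target 13 comes from 4,6-dibromo-1H-indole-3-carboxylic acid 11 with two equivalents of NBS: one replaces the C3 carboxyl with loss of CO2, the other substitutes C2–H. Acid 11 comes from its tert-butyl ester 10.
- Key disconnection: the C2–C3 bond of the pyrrole ring. Ester 10 comes from the ortho-isocyanoarylacetate 8 by Cu2O catalysis. The benzene ring is bought; the pyrrole ring is the only ring formed (step 7).
- Structural feature: C2 is a single carbon between N1 and C3, so it can be carried on nitrogen as an isocyanide carbon. C3 is benzylic to C3a and peri to the C4 bromine, and an ester acidifies it; that ester later leaves as CO2 when bromine enters.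
- Isocyanide 8 comes from the formamide, the aniline and the nitro ester 5. Ester 5 comes from SNAr of the mixed malonate 3 on fluoronitroarene 2, then loss of the methyl ester. The fluorine sits between NO2 and Br, so it fixes the side-chain position. Arene 2 comes from bromination of 1.

Key step: step 7

Remark: the target is achiral; compound 4 and the transient 9 are racemic and their stereocentres disappear in the following transformation.

**Route**

Step 1
Reactants: 1 4-bromo-1-fluoro-2-nitrobenzene
Product: 2 1,5-dibromo-2-fluoro-3-nitrobenzene
Conditions: NBS (1.2 equiv), conc. H2SO4, 60 °C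
Reagents that add atoms: N-bromosuccinimide, O=C1CCC(=O)N1Br
Why: Electrophilic aromatic bromination of a deactivated arene with acid-activated NBS should go only to C6, the one open position that is ortho to the π-donating fluorine and meta to the nitro group, the other two open positions being ortho or para to nitro.

Step 2
Reactants: 2 1,5-dibromo-2-fluoro-3-nitrobenzene; 3 tert-butyl methyl malonate
Product: 4 1-tert-butyl 3-methyl 2-(2,4-dibromo-6-nitrophenyl)propanedioate (racemic)
Conditions: K2CO3 (2.5 equiv), DMF, 50 °C
Reagents that add atoms: none
Why: Nucleophilic aromatic substitution through a Meisenheimer adduct should displace only fluoride, the sole halogen ortho to the nitro group, while both bromines are meta to it and unactivated.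

Step 3
Reactants: 4 1-tert-butyl 3-methyl 2-(2,4-dibromo-6-nitrophenyl)propanedioate
Product: 5 tert-butyl 2-(2,4-dibromo-6-nitrophenyl)acetate
Conditions: LiCl (2 equiv), H2O (2 equiv), DMSO, 110 °C
Reagents that add atoms: none
Why: Krapcho dealkoxycarbonylation: chloride removes the methyl group by SN2 attack, which a tert-butyl group cannot undergo, and the carboxylate loses CO2 to a nitroaryl- and ester-stabilised carbanion that water protonates, so only the methyl ester should be lost.

Step 4
Reactants: 5 tert-butyl 2-(2,4-dibromo-6-nitrophenyl)acetate
Product: 6 tert-butyl 2-(2-amino-4,6-dibromophenyl)acetate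
Conditions: Fe powder (5 equiv), NH4Cl, EtOH/H2O (4:1), 70 °C
Reagents that add atoms: none
Why: Béchamp-type iron reduction under near-neutral conditions reduces the nitro group without hydrogenolysis of C–Br, and the bulky tert-butyl ester together with the weakly nucleophilic dibromoaniline should hold back lactamisation to the oxindole.

Step 5
Reactants: 6 tert-butyl 2-(2-amino-4,6-dibromophenyl)acetate
Product: 7 tert-butyl 2-(2,4-dibromo-6-formamidophenyl)acetate
Conditions: HCO2H/Ac2O (premixed, 55 °C, 2 h), then 6, THF, 0 °C
Reagents that add atoms: acetic formic anhydride, CC(=O)OC=O (generated from formic acid, OC=O, and acetic anhydride, CC(=O)OC(C)=O)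
Why: N-Formylation by the mixed anhydride, whose formyl carbonyl is the more electrophilic one, is fast at 0 °C even for an electron-poor aniline and should leave the tert-butyl ester intact.

Step 6
Reactants: 7 tert-butyl 2-(2,4-dibromo-6-formamidophenyl)acetate
Product: 8 tert-butyl 2-(2,4-dibromo-6-isocyanophenyl)acetate
Conditions: POCl3 (1.2 equiv), Et3N (5 equiv), CH2Cl2, −20 to 0 °C, then ice water
Reagents that add atoms: none
Why: Dehydration of an N-aryl formamide with POCl3 and a tertiary amine (O-phosphorylation, then α-elimination) is the standard isocyanide synthesis, and the cold, mildly basic medium should neither enolise the ester productively nor touch the aryl bromides.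

Step 7
Reactants: 8 tert-butyl 2-(2,4-dibromo-6-isocyanophenyl)acetate
Product: 10 tert-butyl 4,6-dibromo-1H-indole-3-carboxylate, via 3H-indole tautomer 9 (not isolated)
Conditions: Cu2O (10 mol %), degassed toluene, 80 °C, Ar
Reagents that add atoms: none
Why: The isocyanide binds monovalent copper of Cu2O, which raises the electrophilicity of the isocyanide carbon and lets the oxide deprotonate the adjacent CH2 that the ester has made acidic; the copper ester enolate then adds through its benzylic carbon to the isocyanide carbon, forming C2–C3 and a 2-cuprio-3H-indole that is protonated to 9 and tautomerises to the aromatic indole 10, returning the catalyst. The closest known reaction is the Ito–Saegusa Cu2O-catalysed cyclisation of ortho-isocyanophenylacetic esters and ortho-(acylmethyl)phenyl isocyanides to 3-acylindoles. The pyrrole ring is closed in a 5-endo-dig mode by α-addition at the terminal isocyanide carbon, which is easy because nucleophile and isocyanide are held ortho on the benzene ring. No stereocentre remains, since the sp3 C3 of 9 is lost on tautomerisation. The step needs chemoselective C–C bond formation in the presence of two aryl C–Br bonds and the acidic ring hydrogen between them; the ester secures this by lowering the pKa of the CH2 so far that neutral, ligand-free Cu2O replaces the lithium amides otherwise required, so that halogen–metal exchange, ring metalation and halogen migration should not compete.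

Step 8
Reactants: 10 tert-butyl 4,6-dibromo-1H-indole-3-carboxylate
Product: 11 4,6-dibromo-1H-indole-3-carboxylic acid
Conditions: TFA/CH2Cl2 (1:3), 0 °C to rt
Reagents that add atoms: none
Why: Acidolysis of the tert-butyl ester by an E1-type cleavage releases isobutene and the acid, and the indole, deactivated by two bromines and the C3 carboxyl, should resist tert-butylation and C3 protonation at room temperature.

Step 9
Reactants: 11 4,6-dibromo-1H-indole-3-carboxylic acid
Product: 13 2,3,4,6-tetrabromo-1H-indole, via 3,4,6-tribromo-1H-indole 12 (not isolated)
Conditions: NBS (2.05 equiv), DMF, 0 °C to rt, dark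
Reagents that add atoms: N-bromosuccinimide, O=C1CCC(=O)N1Br
Why: Bromodecarboxylation by ipso electrophilic substitution: the first bromonium equivalent attacks C3, the most nucleophilic indole position, and the 3-bromo-3H-indolium acid rearomatises by loss of CO2 to 12, after which the second equivalent brominates C2, the only free pyrrole position, as is usual for 3-haloindoles.

**Compound list**

1 | 4-bromo-1-fluoro-2-nitrobenzene | O=[N+]([O-])c1cc(Br)ccc1F | starting material
2 | 1,5-dibromo-2-fluoro-3-nitrobenzene | O=[N+]([O-])c1cc(Br)cc(Br)c1F | intermediate
3 | tert-butyl methyl malonate | COC(=O)CC(=O)OC(C)(C)C | starting material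
4 | 1-tert-butyl 3-methyl 2-(2,4-dibromo-6-nitrophenyl)propanedioate, racemic | COC(=O)C(C(=O)OC(C)(C)C)c1c(Br)cc(Br)cc1[N+](=O)[O-] | intermediate
5 | tert-butyl 2-(2,4-dibromo-6-nitrophenyl)acetate | CC(C)(C)OC(=O)Cc1c(Br)cc(Br)cc1[N+](=O)[O-] | intermediate
6 | tert-butyl 2-(2-amino-4,6-dibromophenyl)acetate | CC(C)(C)OC(=O)Cc1c(Br)cc(Br)cc1N | intermediate
7 | tert-butyl 2-(2,4-dibromo-6-formamidophenyl)acetate | CC(C)(C)OC(=O)Cc1c(Br)cc(Br)cc1NC=O | intermediate
8 | tert-butyl 2-(2,4-dibromo-6-isocyanophenyl)acetate | CC(C)(C)OC(=O)Cc1c(Br)cc(Br)cc1[N+]#[C-] | intermediate
9 | tert-butyl 4,6-dibromo-3H-indole-3-carboxylate, racemic, formed in the flask and not isolated | CC(C)(C)OC(=O)C1C=Nc2cc(Br)cc(Br)c12 | intermediate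
10 | tert-butyl 4,6-dibromo-1H-indole-3-carboxylate | CC(C)(C)OC(=O)c1c[nH]c2cc(Br)cc(Br)c12 | intermediate
11 | 4,6-dibromo-1H-indole-3-carboxylic acid | OC(=O)c1c[nH]c2cc(Br)cc(Br)c12 | intermediate
12 | 3,4,6-tribromo-1H-indole, formed in the flask and not isolated | Brc1c[nH]c2cc(Br)cc(Br)c12 | intermediate
13 | 2,3,4,6-tetrabromo-1H-indole | Brc1cc(Br)c2c(Br)c(Br)[nH]c2c1 | target

**Step count**

Total step count: 9. Longest linear sequence: 9 steps (1 to 13).

**Steps most likely to fail**

Step 7. The copper-mediated closure may stall if the benzylic carbon, crowded by the ortho bromine, is metalated too slowly, so that isocyanide oligomerisation on the copper surface or hydrolysis back to the formamide overtakes ring closure. The fallback forms the pyrrole ring from the other side, at N1–C2. It sets out from nitro ester 5. Condensation with tert-butoxybis(dimethylamino)methane (or DMF dimethyl acetal) in DMF at 90–100 °C should give the enamino ester tert-butyl 2-(2,4-dibromo-6-nitrophenyl)-3-(dimethylamino)prop-2-enoate F1. Its alkene geometry is not controlled and is immaterial. Reduction of F1 with Fe in AcOH at 60–80 °C then gives the aniline, which adds to the enamine carbon and expels dimethylamine in a Leimgruber–Batcho-type reductive cyclisation. The fallback returns to the route at indole ester 10.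

Step 9. The double bromination may go astray in three ways: ipso attack at C3 slowed by the peri bromine, over-bromination of the benzene ring, or oxidation of the electron-rich pyrrole ring by NBS in wet solvent. The fallback separates decarboxylation from halogenation. It sets out from acid 11. Acid-promoted protodecarboxylation (AcOH/aq. HCl, 90 °C) should give 4,6-dibromo-1H-indole F2. C–H bromination at C3 with one equivalent of pyridinium tribromide in pyridine at 0 °C then gives 12, where the fallback returns to the route. Compound 12 is isolated and taken to 13 with one further equivalent of NBS.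

Step 3. The selective loss of one ester may fail through thermal or base-induced cleavage of the tert-butyl ester as well, leading to the free acid or to full decarboxylation. The fallback gives up the selectivity requirement. It sets out from fluoroarene 2. SNAr with dimethyl malonate (K2CO3, DMF, 50 °C) should give dimethyl 2-(2,4-dibromo-6-nitrophenyl)propanedioate F3. Hydrolysis and decarboxylation in 6 M HCl/AcOH at reflux give 2-(2,4-dibromo-6-nitrophenyl)acetic acid F4. Esterification with Boc2O and DMAP in tert-butanol then returns to the route at nitro ester 5.

**Further compounds**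

F1 | step 7 | tert-butyl 2-(2,4-dibromo-6-nitrophenyl)-3-(dimethylamino)prop-2-enoate | CN(C)C=C(C(=O)OC(C)(C)C)c1c(Br)cc(Br)cc1[N+](=O)[O-]
F2 | step 9 | 4,6-dibromo-1H-indole | Brc1cc(Br)c2cc[nH]c2c1
F3 | step 3 | dimethyl 2-(2,4-dibromo-6-nitrophenyl)propanedioate | COC(=O)C(C(=O)OC)c1c(Br)cc(Br)cc1[N+](=O)[O-]
F4 | step 3 | 2-(2,4-dibromo-6-nitrophenyl)acetic acid | OC(=O)Cc1c(Br)cc(Br)cc1[N+](=O)[O-]
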